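- My closed, stirred vessel holds X, J and Z at constant temperature and constant volume.

X 0.050 M; J 1.00 equiv; Z 1.00 equiv; time 25 h

    X + J → X.J (k1 = 0.15 L mol⁻¹ s⁻¹)
    J + Z → J.Z (k2 = 0.14 L mol⁻¹ s⁻¹)
    X.J ⇌ G (K3 = 1.3, k3 = 0.0064 s⁻¹)

- the X.J standing at 25 h, as a percentage of the X charged
- the G standing at 25 h, as a percentage of the X charged

- X and Z together offer twice the ends that J can serve, so J is the limiting reagent. The half-life of X by the first step, 1.5 min, and that of J by the second, 1.7 min, each with the other concentrations as charged, are far shorter than 25 h, so I count the J charged as used.
- I follow one J to its first fork. The quantity I carry is the selectivity factor: how many times likelier a given X is to take a J than a given Z is, 1.07.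
- With cX equal to cZ at the start, that J goes to X with chance 51.7%.
- A link then meets the second fork. The third step relaxes with a half-life of 1.02 min, far shorter than 25 h, so I take K3 as cG/cX.J, and X.J keeps 43.5% of the X taken up, with G holding the rest.
- My first figures are therefore 22.5% X.J and 29.2% G.
- The weak link is the first chance, because X is used faster than Z and cX falls behind cZ. Both meet the same J, so ln(X left) is the factor times ln(Z left).
- Taking Z left as 51.7% gives X left as 49.3%. X's share of what is lost is then 51.2%.
- I commit to 22.3% X.J and 28.9% G.
- The forecast gives 22.3% and 28.9%, saying that “X and Z split J almost evenly, with the slightly faster X taking about 51%”.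
- The simulation of this flask gives 22.3% X.J and 28.9% G.
- This flask ends with Z at 51.2% of its own charge, and raising that to the factor gives 48.9%, beside the 48.8% of the X charged standing as X. The neighbour differs by holding 4.00 equiv of Z. There a J first goes to X with chance 21.1%, so I take X left as 78.9% and Z left as 80.1%, each of its own charge. X's share is 21.0%, which makes 9.13% X.J and 11.9% G. The neighbour's simulation gives 9.13% X.J and 11.9% G.

All constants were chosen freely; what happens was integrated by code.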